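**Plan**

1. Retrosynthesis: the CHO on C2 and the CH2OH on C3 are folded into a five-membered cyclic acetal. The bonds C2–C3 and C1–C8a of the dihydronaphthalene are then cut in one operation, leaving an acyclic acetal-tethered 1,6-enyne. Its acetal C–O bonds and aryl–alkyne bonds lead back to coniferaldehyde, propargyl alcohol and 4-bromo-2-methoxyphenol.
2. Enabling feature (C1 = ArCH, C2 = CH(CHO), C3 = C(CH2OH)=, C4 = vinylic CH, ring A = C4a, C5–C8, C8a): ring A with C4=C3 is a 4-oxygenated 3-methoxyphenyl alkyne in disguise, C1–C2 is the E alkene of coniferaldehyde, and the formyl and hydroxymethyl carbons are one oxygen apart, so they can serve as the tether.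
3. Forward: silylated coniferaldehyde is converted into its dimethyl acetal. Sonogashira coupling gives a 3-arylpropargyl alcohol, and two molecules of it are exchanged into the acetal so that the enyne has no stereocentre. One gold-catalysed step closes the cyclic acetal (C2–C3) and the carbocycle (C1–C8a); acetal hydrolysis and desilylation finish the synthesis.
4. Stereochemistry: C2 comes from face selection on the achiral enyne by a chiral gold catalyst. C1 comes from the E alkene, whose geometry is relayed into the trans C1/C2 relationship. The acetal carbon is a temporary centre that disappears on hydrolysis.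

Key step: step 6

Remark: the target and its bis-silyl precursor are γ-hydroxy aldehydes in ring–chain equilibrium with five-membered lactols; each is treated as one compound and written in the open form of the target.
Remark: the sense of induction of the chiral gold complex on this tether cannot be predicted with confidence; the ligand enantiomer to be used is assigned by the first experiment.
TBS = tert-butyldimethylsilyl.

**Route**

Step 1
Reactants: 1 coniferaldehyde, (E)-3-(4-hydroxy-3-methoxyphenyl)prop-2-enal
Product: 2 (E)-3-[4-(TBS-oxy)-3-methoxyphenyl]prop-2-enal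
Conditions: TBSCl, imidazole, DMF, 0 °C to rt
Reagents that add atoms: tert-butyldimethylsilyl chloride, CC(C)(C)[Si](C)(C)Cl
Why: Standard silylation of a phenol with a silyl chloride and imidazole, in which the enal is inert and the silyl ether later makes the aryl group a strong donor for the benzylic cation at C1.

Step 2
Reactants: 2 (E)-3-[4-(TBS-oxy)-3-methoxyphenyl]prop-2-enal
Product: 3 dimethyl acetal of 2, (E)-tert-butyl[4-(3,3-dimethoxyprop-1-enyl)-2-methoxyphenoxy]dimethylsilane
Conditions: HC(OMe)3, MeOH, PPTS (cat.), rt; Et3N quench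
Reagents that add atoms: trimethyl orthoformate, COC(OC)OC; methanol, CO
Why: Acid-catalysed acetalisation with an orthoformate as water scavenger is routine for cinnamaldehydes, and the weak pyridinium acid with a triethylamine quench should keep the aryl silyl ether, the E alkene and the acid-labile product intact.

Step 3
Reactants: 4 4-bromo-2-methoxyphenol
Product: 5 (4-bromo-2-methoxyphenoxy)(tert-butyl)dimethylsilane
Conditions: TBSCl, imidazole, DMF, rt
Reagents that add atoms: tert-butyldimethylsilyl chloride, CC(C)(C)[Si](C)(C)Cl
Why: Phenol silylation as in step 1, which masks the acidic OH before the palladium coupling and gives ring A the same protecting group as the pendant ring.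

Step 4
Reactants: 5 (4-bromo-2-methoxyphenoxy)(tert-butyl)dimethylsilane; 6 propargyl alcohol (prop-2-yn-1-ol)
Product: 7 3-[4-(TBS-oxy)-3-methoxyphenyl]prop-2-yn-1-ol
Conditions: PdCl2(PhCN)2 (3 mol %), [HP(t-Bu)3]BF4 (6 mol %), CuI (2 mol %), i-Pr2NH, dioxane, rt
Reagents that add atoms: none
Why: Sonogashira coupling, in which the bulky electron-rich tri-tert-butylphosphine ligand lets electron-rich aryl bromides react at room temperature, conditions that leave the aryl silyl ether and the free propargylic OH untouched.

Step 5
Reactants: 3 dimethyl acetal of 2; 7 3-[4-(TBS-oxy)-3-methoxyphenyl]prop-2-yn-1-ol (2.3 equiv)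
Product: 9 bis{3-[4-(TBS-oxy)-3-methoxyphenyl]prop-2-ynyl} acetal of 2, via mixed methyl arylpropargyl acetal 8 (not isolated)
Conditions: PPTS (5 mol %), toluene, 50 °C, 120 mbar (MeOH distilled off); Et3N quench
Reagents that add atoms: none
Why: Acid-catalysed transacetalisation, in which the stabilised cinnamyl-type oxocarbenium ion exchanges both methoxy groups and continuous removal of methanol drives the equilibrium past mixed acetal 8 to the symmetric acetal, which unlike 8 carries no stereocentre.

Step 6
Reactants: 9 bis(3-arylprop-2-ynyl) acetal of 2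
Product: 10 (9S,9aR)-7-(TBS-oxy)-9-[4-(TBS-oxy)-3-methoxyphenyl]-6-methoxy-1-{3-[4-(TBS-oxy)-3-methoxyphenyl]prop-2-ynyloxy}-1,3,9,9a-tetrahydronaphtho[2,3-c]furan (target numbering C1 S, C2 R; aryl trans to the acetal carbon; acetal carbon as epimer mixture)
Conditions: DTBM-SEGPHOS(AuCl)2 (3 mol %) as the single enantiomer that leads to (9S,9aR)-10, AgNTf2 (6 mol %; AgCl filtered off), 2,6-di-tert-butylpyridine (5 mol %), 4 Å MS, CH2Cl2, −20 to 0 °C
Reagents that add atoms: none
Why: Proposed new method: the chiral cationic gold complex binds one aryl alkyne of 9, the alkene carbon C2 attacks C3 anti to gold to give a cyclopropyl gold carbene that behaves as a C1 benzylic cation stabilised by the para-silyloxy group, C8a of ring A captures C1, and rearomatisation followed by protodeauration leaves C4–H; the closest known reaction type is the gold-catalysed formal [4+2] cycloaddition of aryl alkynes with alkenes in carbon- and sulfonamide-tethered 1,6-enynes, enantioselective versions with chiral phosphine–gold complexes included, whereas an acetal tether has not been shown. The five-membered cyclic acetal closes 5-exo-dig (C2 onto C3), and the six-membered carbocycle closes by intramolecular Friedel–Crafts alkylation of C8a by C1, the second bond of a stepwise [4+2]. C2 is set by the alkene face that the ligand-bound gold–alkyne unit can reach, which is pure catalyst control because 9 has two identical propargyl arms and no stereocentre, and C1 follows from C2 because the cyclopropane-like intermediate transmits the E geometry stereospecifically into the trans C1/C2 relationship. The step needs exo and not endo attack on the alkyne, and the strongly cation-stabilising 4-silyloxy-3-methoxyphenyl group on C1 together with the well-placed nucleophilic ring A is expected to channel the intermediate into the open-cation Friedel–Crafts path instead of 6-endo cyclopropanation. It further needs arylation para to the ring-A methoxy group, for which the other ortho position is flanked by the alkyne carbon and the methoxy group and should not compete, and it needs the acid-labile acetal to survive, which the filtered silver-free catalyst solution, the hindered pyridine buffer, molecular sieves and low temperature should secure. Both acetal epimers of 10 are acceptable because the acetal carbon ceases to be a stereocentre in step 7.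

Step 7
Reactants: 10 cyclic arylpropargyl acetal
Product: 12 (1S,2R)-7-(TBS-oxy)-1-[4-(TBS-oxy)-3-methoxyphenyl]-3-(hydroxymethyl)-6-methoxy-1,2-dihydronaphthalene-2-carbaldehyde, via lactol 11 (not isolated)
Conditions: PPTS (0.2 equiv), acetone/H2O 5:1, 35 °C
Reagents that add atoms: water, O
Why: Hydrolysis of a tetrahydrofuranyl-type mixed acetal under mild aqueous acid, which should cleave both acetal epimers to the same lactol and open hydroxy aldehyde, leave the aryl silyl ethers and the C2 stereocentre untouched and return alcohol 7 for reuse in step 5.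

Step 8
Reactants: 12 bis-silyl hydroxy aldehyde
Product: 13 (1S,2R)-7-hydroxy-1-(4-hydroxy-3-methoxyphenyl)-3-(hydroxymethyl)-6-methoxy-1,2-dihydronaphthalene-2-carbaldehyde (target)
Conditions: TBAF, AcOH (1:1), THF, 0 °C
Reagents that add atoms: none
Why: Fluoride cleavage of aryl silyl ethers, buffered with acetic acid so that neither phenoxide nor free fluoride can epimerise C2 or move the C3=C4 double bond into conjugation with the aldehyde.

**Compound list**

1 | coniferaldehyde, (E)-3-(4-hydroxy-3-methoxyphenyl)prop-2-enal | COc1cc(/C=C/C=O)ccc1O | starting material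
2 | (E)-3-[4-(tert-butyldimethylsilyloxy)-3-methoxyphenyl]prop-2-enal | COc1cc(/C=C/C=O)ccc1O[Si](C)(C)C(C)(C)C | intermediate
3 | (E)-tert-butyl[4-(3,3-dimethoxyprop-1-enyl)-2-methoxyphenoxy]dimethylsilane | COc1cc(/C=C/C(OC)OC)ccc1O[Si](C)(C)C(C)(C)C | intermediate
4 | 4-bromo-2-methoxyphenol | COc1cc(Br)ccc1O | starting material
5 | (4-bromo-2-methoxyphenoxy)(tert-butyl)dimethylsilane | COc1cc(Br)ccc1O[Si](C)(C)C(C)(C)C | intermediate
6 | prop-2-yn-1-ol (propargyl alcohol) | C#CCO | starting material
7 | 3-[4-(tert-butyldimethylsilyloxy)-3-methoxyphenyl]prop-2-yn-1-ol | COc1cc(C#CCO)ccc1O[Si](C)(C)C(C)(C)C | intermediate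
8 | mixed methyl 3-arylprop-2-ynyl acetal of 2 (racemic at the acetal carbon, not isolated) | COC(OCC#Cc1ccc(O[Si](C)(C)C(C)(C)C)c(OC)c1)/C=C/c1ccc(O[Si](C)(C)C(C)(C)C)c(OC)c1 | intermediate
9 | (E)-3-[4-(TBS-oxy)-3-methoxyphenyl]prop-2-enal bis{3-[4-(TBS-oxy)-3-methoxyphenyl]prop-2-ynyl} acetal | COc1cc(/C=C/C(OCC#Cc2ccc(O[Si](C)(C)C(C)(C)C)c(OC)c2)OCC#Cc2ccc(O[Si](C)(C)C(C)(C)C)c(OC)c2)ccc1O[Si](C)(C)C(C)(C)C | intermediate
10 | (9S,9aR)-7-(TBS-oxy)-9-[4-(TBS-oxy)-3-methoxyphenyl]-6-methoxy-1-{3-[4-(TBS-oxy)-3-methoxyphenyl]prop-2-ynyloxy}-1,3,9,9a-tetrahydronaphtho[2,3-c]furan, acetal carbon as epimer mixture | COc1cc([C@H]2c3cc(O[Si](C)(C)C(C)(C)C)c(OC)cc3C=C3COC(OCC#Cc4ccc(O[Si](C)(C)C(C)(C)C)c(OC)c4)[C@H]23)ccc1O[Si](C)(C)C(C)(C)C | intermediate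
11 | (9S,9aR)-7-(TBS-oxy)-9-[4-(TBS-oxy)-3-methoxyphenyl]-6-methoxy-1,3,9,9a-tetrahydronaphtho[2,3-c]furan-1-ol (lactol, anomer mixture, not isolated) | COc1cc([C@H]2c3cc(O[Si](C)(C)C(C)(C)C)c(OC)cc3C=C3COC(O)[C@H]23)ccc1O[Si](C)(C)C(C)(C)C | intermediate
12 | (1S,2R)-7-(TBS-oxy)-1-[4-(TBS-oxy)-3-methoxyphenyl]-3-(hydroxymethyl)-6-methoxy-1,2-dihydronaphthalene-2-carbaldehyde | COc1cc([C@H]2c3cc(O[Si](C)(C)C(C)(C)C)c(OC)cc3C=C(CO)[C@@H]2C=O)ccc1O[Si](C)(C)C(C)(C)C | intermediate
13 | (1S,2R)-7-hydroxy-1-(4-hydroxy-3-methoxyphenyl)-3-(hydroxymethyl)-6-methoxy-1,2-dihydronaphthalene-2-carbaldehyde | COc1cc([C@H]2c3cc(O)c(OC)cc3C=C(CO)[C@@H]2C=O)ccc1O | target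

**Step count and risks**

Total steps: 8. Longest linear sequence: 6 steps (1, 2, 5, 6, 7, 8; the branch through steps 3 and 4 is equally long).

Steps most likely to fail:

1. Step 6 (proposed new method). The gold–alkyne intermediate may leave the exo manifold, either by attack of C2 on the aryl-bearing alkyne carbon with 6-endo cyclopropanation or by addition of an acetal oxygen to the alkyne. The acetal may also ionise at the Lewis-acidic metal, or the catalyst may discriminate the alkene faces poorly.
Fallback by known chemistry, setting out from 2 and 7 and returning at 13: the carbocycle is closed by the acid-promoted Friedel–Crafts cyclisation established for 2,3-bis(arylidene)succinic acid derivatives, here at the aldehyde/alcohol oxidation level. Aldehyde 2 is brominated (Br2, CH2Cl2, −78 °C) to 2,3-dibromo aldehyde F1, which is not isolated and loses HBr with Et3N to give (Z)-α-bromo enal F2. Alcohol 7 undergoes hydroxyl-directed trans-hydrostannation (Bu3SnH, [Cp*RuCl]4 cat., CH2Cl2), which places tin on the carbon next to CH2OH and cis to the aryl group, to give (Z)-2-stannyl allylic alcohol F3. Silylation (TBSCl, imidazole) gives silyl ether F4. Stille coupling of F2 with F4 (Pd(PPh3)4, CuI, CsF, DMF) gives (E,E)-dienal F5, in which both aryl groups lie cis to the new C2–C3 bond. With TFA in CH2Cl2 at −20 °C the protonated enal should be attacked at C1 by ring A para to its methoxy group, and tautomerisation of the enol should give the trans aldehyde as the racemate. The (1S,2R) enantiomer, tris-silyl aldehyde F6, is collected by HPLC on a chiral stationary phase and desilylated with buffered fluoride as in step 8 to give 13.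

2. Step 5. Exchange may stall at the mixed acetal, and prolonged acid contact with a non-volatile alcohol may cause allylic transposition or hydrolysis of the cinnamyl-type acetal.
Fallback, setting out from 3 and returning at 9: the order of the two bond formations is inverted, so that the acid-catalysed exchange is run with a cheap, volatile alcohol in large excess and the aryl groups are attached afterwards under basic conditions. Acetal 3 is warmed with propargyl alcohol 6 as co-solvent and PPTS while methanol distils, passing through methyl prop-2-ynyl acetal F7 (not isolated) to bis(prop-2-ynyl) acetal F8. Twofold Sonogashira coupling of F8 with bromide 5 under the conditions of step 4 then gives 9 by way of mono-arylated acetal F9 (not isolated).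

3. Step 8. Desilylation in the presence of the free aldehyde may be accompanied by epimerisation at C2 or by migration of the ring double bond into conjugation once phenoxide is generated.
Fallback, setting out from 10 and returning at 13: the two unmasking steps are inverted so that the aldehyde never meets fluoride. Acetal 10, which has no acidic C–H, is desilylated with TBAF in THF to tris-phenol acetal F10, and mild aqueous acid as in step 7 then releases 13 directly together with the phenolic propargyl alcohol.

**Further compounds**

F1 | step 6 | 2,3-dibromo-3-[4-(TBS-oxy)-3-methoxyphenyl]propanal (diastereomer mixture, not isolated) | COc1cc(C(Br)C(Br)C=O)ccc1O[Si](C)(C)C(C)(C)C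
F2 | step 6 | (Z)-2-bromo-3-[4-(TBS-oxy)-3-methoxyphenyl]prop-2-enal | COc1cc(/C=C(\Br)C=O)ccc1O[Si](C)(C)C(C)(C)C
F3 | step 6 | (Z)-3-[4-(TBS-oxy)-3-methoxyphenyl]-2-(tributylstannyl)prop-2-en-1-ol | CCCC[Sn](CCCC)(CCCC)/C(CO)=C\c1ccc(O[Si](C)(C)C(C)(C)C)c(OC)c1
F4 | step 6 | TBS ether of F3, (Z)-tributyl{3-[4-(TBS-oxy)-3-methoxyphenyl]-1-(TBS-oxy)prop-2-en-2-yl}stannane | CCCC[Sn](CCCC)(CCCC)/C(CO[Si](C)(C)C(C)(C)C)=C\c1ccc(O[Si](C)(C)C(C)(C)C)c(OC)c1
F5 | step 6 | (E,E)-dienal, (2E)-3-[4-(TBS-oxy)-3-methoxyphenyl]-2-{(1E)-2-[4-(TBS-oxy)-3-methoxyphenyl]-1-(TBS-oxymethyl)vinyl}prop-2-enal | CC(C)(C)[Si](C)(C)Oc1ccc(/C=C(/C=O)\C(=C/c2ccc(O[Si](C)(C)C(C)(C)C)c(OC)c2)CO[Si](C)(C)C(C)(C)C)cc1OC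
F6 | step 6 | (1S,2R)-7-(TBS-oxy)-1-[4-(TBS-oxy)-3-methoxyphenyl]-6-methoxy-3-(TBS-oxymethyl)-1,2-dihydronaphthalene-2-carbaldehyde (formed as the racemate, this enantiomer collected after resolution) | COc1cc([C@H]2c3cc(O[Si](C)(C)C(C)(C)C)c(OC)cc3C=C(CO[Si](C)(C)C(C)(C)C)[C@@H]2C=O)ccc1O[Si](C)(C)C(C)(C)C
F7 | step 5 | mixed methyl prop-2-ynyl acetal of 2 (racemic, not isolated) | COC(OCC#C)/C=C/c1ccc(O[Si](C)(C)C(C)(C)C)c(OC)c1
F8 | step 5 | bis(prop-2-ynyl) acetal of 2 | C#CCOC(OCC#C)/C=C/c1ccc(O[Si](C)(C)C(C)(C)C)c(OC)c1
F9 | step 5 | mono-arylated acetal, prop-2-ynyl 3-[4-(TBS-oxy)-3-methoxyphenyl]prop-2-ynyl acetal of 2 (racemic, not isolated) | C#CCOC(OCC#Cc1ccc(O[Si](C)(C)C(C)(C)C)c(OC)c1)/C=C/c1ccc(O[Si](C)(C)C(C)(C)C)c(OC)c1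
F10 | step 8 | desilylated 10, (9S,9aR)-9-(4-hydroxy-3-methoxyphenyl)-1-[3-(4-hydroxy-3-methoxyphenyl)prop-2-ynyloxy]-6-methoxy-1,3,9,9a-tetrahydronaphtho[2,3-c]furan-7-ol (acetal epimers) | COc1cc([C@H]2c3cc(O)c(OC)cc3C=C3COC(OCC#Cc4ccc(O)c(OC)c4)[C@H]23)ccc1O
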